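A direct plan would C-propanoylate 2-methylphloroglucinol (A1) to ketone A2, O-methylate A2 at the hydroxyl para to the acyl group to give A3, aminomethylate A3 to the Mannich base A4, and heat A4 with A2 so that the o-quinone methide A5 is trapped by the free ring carbon of A2.
Its weakest steps would be:
- The mono-O-methylation of triol A2 to A3 would rest on stoichiometry and a small acidity difference among three phenols, so di-ether, C-methylated material and unreacted A2 would have to be separated.
- The last-step union of A4 (via A5) with A2 would be exposed to self-condensation, and methylene-bridged acylphloroglucinols can exchange their halves by retro-addition under heat, so symmetrical dimers would contaminate the crossed product.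
- The Friedel–Crafts acylation of unprotected A1 with excess AlCl3 would suffer O-acylation, diacylation and a difficult work-up on a very electron-rich triol.
In that plan every substituent would be placed by the directing effects of a preformed benzene ring.

**Retrosynthetic overview**
Each ring is a C-methyl propanoyl-phloroglucinol, i.e. a cyclised tetraketide; rings A and B differ only at the oxygen para to the propanoyl group (C4–OH in ring A, C6'–OMe in ring B).
Both benzene rings are cut at the bond between the propanoyl-bearing carbon and a neighbouring C–OH (C1–C6 of ring A, C3'–C2' of ring B), which leads back to the methylene-bridged bis(2H-pyran-2-one) 9, whose 4-OH and 4-OMe are those two oxygens.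
9 arises from two lateral acylations of bis-pyranone 7; 7 arises from a crossed reductive alkylation of pyranone 3 with pyranone aldehyde 5, both made from 3-methylpentane-2,4-dione (1).
Ring order: the two pyranone rings first (steps 1–4), the two benzene rings last and together (step 6).
The methyl ether enters as methoxide on a chloropyranone that has no hydroxyl, the bridge is built between unlike partners before any arene exists, and no arene is acylated, so the three weak steps do not occur.

Key step: step 6

Remark: the target has no stereocentre; pyranones and phenols are drawn in one tautomeric form each.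

Step 1
Reactants: 1 3-methylpentane-2,4-dione
Product: 3 4-hydroxy-5,6-dimethyl-2H-pyran-2-one, via 4-methyl-3,5-dioxohexanoic acid 2 (not isolated)
Conditions: LiN(iPr)2 (LDA, 2.2 equiv), THF, −78 → 0 °C; CO2, −78 °C; cold 2 M HCl, extract; crude acid, 1,1'-carbonyldiimidazole (1.3 equiv), THF, rt; 1 M HCl
Reagents that add atoms: carbon dioxide O=C=O
Why: The 1,3-diketone dianion should be carboxylated only at its more basic terminal carbon (γ-carboxylation of a β-diketone dianion), and carbonyldiimidazole then activates the acid of 2 so that the enol oxygen of the C5 ketone closes the 4-hydroxy-2-pyranone (enol lactonisation), the C4 methyl of the acid becoming the C5 methyl of the ring.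

Step 2
Reactants: 3 4-hydroxy-5,6-dimethyl-2H-pyran-2-one
Product: 4 4-chloro-5,6-dimethyl-2-oxo-2H-pyran-3-carbaldehyde
Conditions: POCl3 (3 equiv), DMF, 0 → 60 °C; ice, aq. NaOAc
Reagents that add atoms: N,N-dimethylformamide CN(C)C=O; phosphoryl chloride O=P(Cl)(Cl)Cl; water O
Why: Vilsmeier–Haack formylation should occur at C3, the only free enol-activated ring carbon (C5 is blocked by its methyl), with the chloroiminium reagent also exchanging the vinylogous-acid OH for Cl, as it does with 4-hydroxy-6-methyl-2-pyranone and 4-hydroxycoumarin.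

Step 3
Reactants: 4 4-chloro-5,6-dimethyl-2-oxo-2H-pyran-3-carbaldehyde
Product: 5 4-methoxy-5,6-dimethyl-2-oxo-2H-pyran-3-carbaldehyde
Conditions: NaOMe (1.05 equiv), MeOH/THF, −20 → 0 °C; aq. NH4Cl
Reagents that add atoms: sodium methoxide [Na+].[O-]C
Why: Addition–elimination (vinylic nucleophilic substitution) of methoxide at C4, a vinylogous acid chloride activated by both the lactone and the aldehyde carbonyl, should be much faster than attack at the lactone carbonyl, so the future ring B methoxy group enters at a carbon with a leaving group and no hydroxyl has to be chosen among several.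

Step 4
Reactants: 3 4-hydroxy-5,6-dimethyl-2H-pyran-2-one; 5 4-methoxy-5,6-dimethyl-2-oxo-2H-pyran-3-carbaldehyde
Product: 7 4-hydroxy-3-[(4-methoxy-5,6-dimethyl-2-oxo-2H-pyran-3-yl)methyl]-5,6-dimethyl-2H-pyran-2-one, via Knoevenagel alkylidene dione 6 (not isolated)
Conditions: diethyl 2,6-dimethyl-1,4-dihydropyridine-3,5-dicarboxylate (Hantzsch ester, 1.2 equiv), L-proline (10 mol %), CH2Cl2, rt
Reagents that add atoms: none
Why: Organocatalytic reductive alkylation: Knoevenagel condensation of the acidic C3–H of 3 with aldehyde 5 gives alkylidene dione 6, whose exocyclic carbon should accept hydride from the Hantzsch ester before a second pyranone can add, and because the partners are unlike from the outset (nucleophile 3, electrophile 5) only the crossed mono-O-methyl bis-pyranone can form.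

Step 5
Reactants: 7 4-hydroxy-3-[(4-methoxy-5,6-dimethyl-2-oxo-2H-pyran-3-yl)methyl]-5,6-dimethyl-2H-pyran-2-one; 8 N-methoxy-N-methylpropanamide
Product: 9 4-hydroxy-3-{[4-methoxy-5-methyl-2-oxo-6-(2-oxobutyl)-2H-pyran-3-yl]methyl}-5-methyl-6-(2-oxobutyl)-2H-pyran-2-one
Conditions: LiN(iPr)2 (LDA, 3.3 equiv), THF/DMPU, −78 °C; 8 (2.4 equiv), −78 → −30 °C; cold 1 M HCl
Reagents that add atoms: none
Why: Base should remove the OH proton and then the two C6–CH3 protons, the only C–H bonds whose carbanions are conjugated through the ring diene to the lactone carbonyl (the C5 methyls and the bridge CH2 are cross-conjugated), and each carbanion is acylated once because the lithium-chelated tetrahedral adduct of the N-methoxy-N-methylamide survives until the quench (lateral acylation of 6-methyl-2-pyranone anions).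

Step 6
Reactants: 9 4-hydroxy-3-{[4-methoxy-5-methyl-2-oxo-6-(2-oxobutyl)-2H-pyran-3-yl]methyl}-5-methyl-6-(2-oxobutyl)-2H-pyran-2-one
Product: 11 1-{3-[(2,4-dihydroxy-6-methoxy-5-methyl-3-propanoylphenyl)methyl]-2,4,6-trihydroxy-5-methylphenyl}propan-1-one (CNP0215809.0), via half-rearranged arylmethyl pyranone 10 (not isolated)
Conditions: Mg(OMe)2 (commercial solution, 8 equiv), MeOH, 25 → 55 °C, Ar; pour into cold 1 M HCl
Reagents that add atoms: none
Why: Methoxide adds to each lactone carbonyl (pyranone C2) and the C2–O1 bond breaks to a transient magnesium-chelated methyl ester/β-diketone chain, in which the doubly activated side-chain CH2 attacks the ester carbon and expels methoxide (intramolecular Claisen condensation) before enolisation to the benzene ring; the neutral 4-methoxy ring should react first (giving 10) and the 4-oxido ring second. The closest known reaction type is the biomimetic conversion of 6-(2-oxoalkyl)-4-hydroxy- and 4-methoxy-2-pyranones into acylphloroglucinols with magnesium methoxide, here run twice in one molecule. Each benzene ring closes by a 6-exo-trig C-acylation that forms the bond between the propanoyl-bearing carbon and a hydroxyl-bearing carbon (C1–C6 of ring A, C3'–C2' of ring B), the cis placement of the ester and C5 across the C3=C4 bond being inherited from the pyranone. No stereocentre is formed. The step needs Claisen rather than aldol closure and a fixed place for the methyl ether: the bridge substituent at pyranone C3 makes the ester α-carbon fully substituted, so the aldol (resorcylate) mode cannot aromatise and stays reversible, and pyranone C4 with its OMe or O− necessarily becomes the oxygen para to the acyl group; any transfer of the methyl ether between the two pyranone halves would be degenerate because they are otherwise identical.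

**Compound list**
1 | 3-methylpentane-2,4-dione | CC(=O)C(C)C(C)=O | starting material
2 | 4-methyl-3,5-dioxohexanoic acid | CC(=O)C(C)C(=O)CC(=O)O | intermediate
3 | 4-hydroxy-5,6-dimethyl-2H-pyran-2-one | CC1=C(C)C(O)=CC(=O)O1 | intermediate
4 | 4-chloro-5,6-dimethyl-2-oxo-2H-pyran-3-carbaldehyde | CC1=C(C)C(Cl)=C(C=O)C(=O)O1 | intermediate
5 | 4-methoxy-5,6-dimethyl-2-oxo-2H-pyran-3-carbaldehyde | COC1=C(C=O)C(=O)OC(C)=C1C | intermediate
6 | 3-[(4-methoxy-5,6-dimethyl-2-oxo-2H-pyran-3-yl)methylidene]-5,6-dimethyl-2H-pyran-2,4(3H)-dione (alkene geometry not defined) | CC1=C(C)C(=O)C(=CC2=C(OC)C(C)=C(C)OC2=O)C(=O)O1 | intermediate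
7 | 4-hydroxy-3-[(4-methoxy-5,6-dimethyl-2-oxo-2H-pyran-3-yl)methyl]-5,6-dimethyl-2H-pyran-2-one | CC1=C(C)C(O)=C(CC2=C(OC)C(C)=C(C)OC2=O)C(=O)O1 | intermediate
8 | N-methoxy-N-methylpropanamide | CCC(=O)N(C)OC | starting material
9 | 4-hydroxy-3-{[4-methoxy-5-methyl-2-oxo-6-(2-oxobutyl)-2H-pyran-3-yl]methyl}-5-methyl-6-(2-oxobutyl)-2H-pyran-2-one | CCC(=O)CC1=C(C)C(O)=C(CC2=C(OC)C(C)=C(CC(=O)CC)OC2=O)C(=O)O1 | intermediate
10 | 3-[(2,4-dihydroxy-6-methoxy-5-methyl-3-propanoylphenyl)methyl]-4-hydroxy-5-methyl-6-(2-oxobutyl)-2H-pyran-2-one | CCC(=O)CC1=C(C)C(O)=C(Cc2c(O)c(C(=O)CC)c(O)c(C)c2OC)C(=O)O1 | intermediate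
11 | 1-{3-[(2,4-dihydroxy-6-methoxy-5-methyl-3-propanoylphenyl)methyl]-2,4,6-trihydroxy-5-methylphenyl}propan-1-one (CNP0215809.0) | CCC(=O)c1c(O)c(C)c(O)c(Cc2c(O)c(C(=O)CC)c(O)c(C)c2OC)c1O | target

**Totals**
Total step count: 6. Longest linear sequence: 6 steps (1 → 3 → 4 → 5 → 7 → 9 → 11; compound 3 from step 1 is used in steps 2 and 4).

**Steps most likely to fail**

Step 6 (double ring transformation). The deprotonated 4-oxido pyranone ring may resist methoxide addition, so the reaction could stall at the half-rearranged stage while prolonged base exposure erodes the side chains or lets the methylene bridge exchange. Fallback, setting out from 9 and returning at 11: Mitsunobu O-benzylation of the single pyranone hydroxyl (BnOH, PPh3, diisopropyl azodicarboxylate, THF) would give 4-(benzyloxy)-3-{[4-methoxy-5-methyl-2-oxo-6-(2-oxobutyl)-2H-pyran-3-yl]methyl}-5-methyl-6-(2-oxobutyl)-2H-pyran-2-one F1, in which both rings are neutral 4-alkoxy pyranones. The same Mg(OMe)2 treatment should then give 1-{4-(benzyloxy)-3-[(2,4-dihydroxy-6-methoxy-5-methyl-3-propanoylphenyl)methyl]-2,6-dihydroxy-5-methylphenyl}propan-1-one F2, and hydrogenolysis (H2, palladium on carbon, Pd/C, EtOAc) would release 11.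

Step 5 (double lateral acylation). Formation of the trianion may be incomplete at the 6-methyl of the oxido ring, or the polyanion may aggregate, which would leave mono-acylated material. Fallback, setting out from 7 and returning at 9: the hydroxyl would be masked first (MOMCl, iPr2NEt, CH2Cl2) as 4-(methoxymethoxy)-3-[(4-methoxy-5,6-dimethyl-2-oxo-2H-pyran-3-yl)methyl]-5,6-dimethyl-2H-pyran-2-one F3, so that only two ordinary vinylogous mono-anions are needed (LDA, 2.2 equiv; then 8). This should give 4-(methoxymethoxy)-3-{[4-methoxy-5-methyl-2-oxo-6-(2-oxobutyl)-2H-pyran-3-yl]methyl}-5-methyl-6-(2-oxobutyl)-2H-pyran-2-one F4, and mild acid (CF3CO2H, CH2Cl2, 0 °C) would return 9.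

Step 4 (crossed reductive alkylation). The Knoevenagel adduct may be trapped by a second molecule of 3 faster than hydride transfer, or the amine catalyst may displace the C4 methoxy group of 5 by addition–elimination. Fallback, setting out from 5 and 3 and returning at 7: Luche reduction of 5 (NaBH4, CeCl3·7H2O, MeOH, −40 °C) would give 3-(hydroxymethyl)-4-methoxy-5,6-dimethyl-2H-pyran-2-one F5. Its methoxy-stabilised cation, formed with catalytic Bi(OTf)3 in MeNO2 at rt, should alkylate C3 of 3 in a dehydrative Friedel–Crafts-type reaction to give 7.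

**Further compounds**
F1 | step 6 | 4-(benzyloxy)-3-{[4-methoxy-5-methyl-2-oxo-6-(2-oxobutyl)-2H-pyran-3-yl]methyl}-5-methyl-6-(2-oxobutyl)-2H-pyran-2-one | CCC(=O)CC1=C(C)C(OCc3ccccc3)=C(CC2=C(OC)C(C)=C(CC(=O)CC)OC2=O)C(=O)O1
F2 | step 6 | 1-{4-(benzyloxy)-3-[(2,4-dihydroxy-6-methoxy-5-methyl-3-propanoylphenyl)methyl]-2,6-dihydroxy-5-methylphenyl}propan-1-one | CCC(=O)c1c(O)c(C)c(OCc3ccccc3)c(Cc2c(O)c(C(=O)CC)c(O)c(C)c2OC)c1O
F3 | step 5 | 4-(methoxymethoxy)-3-[(4-methoxy-5,6-dimethyl-2-oxo-2H-pyran-3-yl)methyl]-5,6-dimethyl-2H-pyran-2-one | CC1=C(C)C(OCOC)=C(CC2=C(OC)C(C)=C(C)OC2=O)C(=O)O1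
F4 | step 5 | 4-(methoxymethoxy)-3-{[4-methoxy-5-methyl-2-oxo-6-(2-oxobutyl)-2H-pyran-3-yl]methyl}-5-methyl-6-(2-oxobutyl)-2H-pyran-2-one | CCC(=O)CC1=C(C)C(OCOC)=C(CC2=C(OC)C(C)=C(CC(=O)CC)OC2=O)C(=O)O1
F5 | step 4 | 3-(hydroxymethyl)-4-methoxy-5,6-dimethyl-2H-pyran-2-one | COC1=C(CO)C(=O)OC(C)=C1C
A1 | direct plan | 2-methylbenzene-1,3,5-triol | Cc1c(O)cc(O)cc1O
A2 | direct plan | 1-(2,4,6-trihydroxy-3-methylphenyl)propan-1-one | CCC(=O)c1c(O)cc(O)c(C)c1O
A3 | direct plan | 1-(2,6-dihydroxy-4-methoxy-3-methylphenyl)propan-1-one | CCC(=O)c1c(O)cc(OC)c(C)c1O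
A4 | direct plan | 1-{3-[(dimethylamino)methyl]-2,6-dihydroxy-4-methoxy-5-methylphenyl}propan-1-one | CCC(=O)c1c(O)c(CN(C)C)c(OC)c(C)c1O
A5 | direct plan | 3-hydroxy-5-methoxy-4-methyl-6-methylidene-2-propanoylcyclohexa-2,4-dien-1-one | CCC(=O)C1=C(O)C(C)=C(OC)C(=C)C1=O
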